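**Plan**

1. Retrosynthesis: the C4(upper)–C6(lower) interflavanyl bond is cut first (Friedel–Crafts). This leaves one monomer, the 7,3',4'-tri-O-allyl 2,3-trans-3,4-cis-flavan-3,4-diol, needed twice: as 3,4-cyclic carbonate 13 (lower unit) and as 3,4-diacetate 15 (upper-unit donor).
2. In the monomer, ring C is contracted rather than opened: its O1–C2 bond is traced back to a 1,2-shift of O1 in a cis-2,3-disubstituted 2,3-dihydrobenzofuran (O1 on the future C3). That O1–C bond comes from a 5-exo phenoxide opening of an epoxy alcohol, and the epoxide from a chalcone (Cα–Cβ, aldol).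
3. Enabling feature: in the lower unit O1 and the C3 oxygen sit on neighbouring carbons, C2 is benzylic to the electron-rich catechol ring B, and the C3 and C4 oxygens are cis. A dihydrobenzofuran whose future C2 and C4 oxygens are tied in a six-membered carbonate therefore holds the O1–C bond and the benzylic C–O bond antiperiplanar, so the two can change places (ring C from five to six atoms, carbonate ring from six to five).
4. Forward order: chalcone, epoxy ketone, epoxy alcohol, dihydrofuran ring, six-membered carbonate, key shift to ring C with its five-membered carbonate; part of 13 becomes donor 15, which is coupled with 13; methanolysis and deallylation finish.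
5. Stereochemistry: Juliá–Colonna epoxidation sets the future C2 and C3, chelation-controlled reduction sets C4, and the key step relays them by two inversions to 2R,3S,4S. The upper C4 is set trans to the 3-acetoxy group by neighbouring-group participation.
6. Phenols are carried as allyl ethers because the final flavan-3,4-diol tolerates neither acid nor hydrogenolysis; they fall last to zerovalent palladium.

Key step: step 9

**Route**

Step 1
Reactants: 1 2,4-dihydroxyacetophenone
Product: 2 1-[4-(allyloxy)-2-hydroxyphenyl]ethan-1-one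
Conditions: allyl bromide (1.05 equiv), K2CO3, acetone, reflux
Reagents that add atoms: allyl bromide, C=CCBr
Why: Williamson etherification, in which the 2-hydroxyl is held in a hydrogen bond to the ketone so that only the 4-hydroxyl should be alkylated.

Step 2
Reactants: 3 3,4-dihydroxybenzaldehyde
Product: 4 3,4-bis(allyloxy)benzaldehyde
Conditions: allyl bromide (2.5 equiv), K2CO3, DMF, 60 °C
Reagents that add atoms: allyl bromide, C=CCBr
Why: twofold Williamson etherification of the catechol, which has no competing site.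

Step 3
Reactants: 2 1-[4-(allyloxy)-2-hydroxyphenyl]ethan-1-one; 4 3,4-bis(allyloxy)benzaldehyde
Product: 5 (E)-1-[4-(allyloxy)-2-hydroxyphenyl]-3-[3,4-bis(allyloxy)phenyl]prop-2-en-1-one
Conditions: KOH (50% aq.), EtOH, 0 °C → rt
Reagents that add atoms: none
Why: Claisen–Schmidt condensation, whose E1cB dehydration should give the (E)-enone, the hydrogen-bonded 2'-hydroxychalcone being stable to the base.

Step 4
Reactants: 5 (E)-1-[4-(allyloxy)-2-hydroxyphenyl]-3-[3,4-bis(allyloxy)phenyl]prop-2-en-1-one
Product: 6 (E)-1-{4-(allyloxy)-2-[(triisopropylsilyl)oxy]phenyl}-3-[3,4-bis(allyloxy)phenyl]prop-2-en-1-one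
Conditions: TIPSOTf, Et3N, DMAP (cat.), CH2Cl2, 0 °C → rt
Reagents that add atoms: triisopropylsilyl trifluoromethanesulfonate, CC(C)[Si](C(C)C)(C(C)C)OS(=O)(=O)C(F)(F)F
Why: O-silylation masks the phenol so that the peroxide of step 5 cannot trigger an Algar–Flynn–Oyamada cyclisation, and the bulky silyl ether should outlast that step yet fall to fluoride in step 7.

Step 5
Reactants: 6 (E)-1-{4-(allyloxy)-2-[(triisopropylsilyl)oxy]phenyl}-3-[3,4-bis(allyloxy)phenyl]prop-2-en-1-one
Product: 7 {4-(allyloxy)-2-[(triisopropylsilyl)oxy]phenyl}[(2R,3S)-3-[3,4-bis(allyloxy)phenyl]oxiran-2-yl]methanone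
Conditions: poly-L-leucine, urea–H2O2, DBU, THF, rt
Reagents that add atoms: urea–hydrogen peroxide, OO.NC(N)=O
Why: Juliá–Colonna epoxidation, in which the helical poly-L-leucine should steer hydroperoxide to one face of the (E)-enone and so set both epoxide carbons (trans, 2R,3S) while the isolated allyl ethers stay inert to the nucleophilic oxidant.

Step 6
Reactants: 7 {4-(allyloxy)-2-[(triisopropylsilyl)oxy]phenyl}[(2R,3S)-3-[3,4-bis(allyloxy)phenyl]oxiran-2-yl]methanone
Product: 8 (S)-{4-(allyloxy)-2-[(triisopropylsilyl)oxy]phenyl}[(2S,3S)-3-[3,4-bis(allyloxy)phenyl]oxiran-2-yl]methanol (erythro)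
Conditions: Zn(BH4)2, Et2O, −30 °C; aq. NH4Cl
Reagents that add atoms: none
Why: chelation-controlled hydride reduction of an α,β-epoxy ketone, in which zinc bridges the carbonyl and epoxide oxygens and hydride enters anti to the epoxide C–C bond, should give the erythro alcohol with the (S)-carbinol that becomes C4.

Step 7
Reactants: 8 (S)-{4-(allyloxy)-2-[(triisopropylsilyl)oxy]phenyl}[(2S,3S)-3-[3,4-bis(allyloxy)phenyl]oxiran-2-yl]methanol
Product: 10 (2S,3S)-6-(allyloxy)-2-{(S)-[3,4-bis(allyloxy)phenyl](hydroxy)methyl}-2,3-dihydro-1-benzofuran-3-ol (2,3-cis), via tetrabutylammonium phenolate 9 (not isolated)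
Conditions: TBAF (1.1 equiv), THF, 0 °C → rt; aq. NH4Cl
Reagents that add atoms: none
Why: fluoride desilylation followed by base-mediated 5-exo-tet epoxide opening (intramolecular Williamson type), in which the phenoxide should attack the epoxide carbon next to the carbinol with inversion, as epoxides of 2-allylphenols do without acid, giving the cis-2,3-disubstituted dihydrobenzofuran and leaving the benzylic carbon as the (S)-alcohol.

Step 8
Reactants: 10 (2S,3S)-6-(allyloxy)-2-{(S)-[3,4-bis(allyloxy)phenyl](hydroxy)methyl}-2,3-dihydro-1-benzofuran-3-ol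
Product: 11 six-membered cyclic carbonate (1,3-dioxan-2-one) of 10, cis-fused to the dihydrofuran ring across C2–C3 and carrying the aryl group on the carbonate ring, configuration unchanged
Conditions: CDI (1.2 equiv), DMAP (cat.), CH2Cl2, rt
Reagents that add atoms: 1,1'-carbonyldiimidazole, O=C(n1ccnc1)n1ccnc1
Why: carbonylation of a 1,3-diol whose two hydroxyls are cis on the dihydrofuran frame, so the six-membered carbonate should close under neutral conditions that spare both benzylic C–O bonds.

Step 9
Reactants: 11 six-membered cyclic carbonate of 10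
Product: 13 3,4-cyclic carbonate of (2R,3S,4S)-7-(allyloxy)-2-[3,4-bis(allyloxy)phenyl]chromane-3,4-diol (2,3-trans-3,4-cis), via oxiranium zwitterion 12 (not isolated)
Conditions: BF3·OEt2 (0.2 equiv), 4 Å molecular sieves, CH2Cl2, −40 → 0 °C; Et3N quench
Reagents that add atoms: none
Why: Proposed new method: BF3 on the carbonyl oxygen weakens the benzylic C–O bond at the catechol-bearing carbon, which in the chair of the dioxanone (O1 and aryl both equatorial) lies antiperiplanar to the O1–C2 bond of the dihydrofuran, so O1 bridges to the benzylic carbon (oxiranium zwitterion 12) and the tethered carbonate oxygen then opens the bridge at the old C2 from the rear, a stepwise dyotropic exchange of two vicinal C–O bonds. The closest known reaction types are the oxiranium-mediated ring expansion of 2-(1-sulfonyloxyalkyl)tetrahydrofurans and 2-(1-hydroxyalkyl)-2,3-dihydrobenzofurans to tetrahydropyrans and chroman-3-ols, the Lewis-acid-promoted dyotropic ring expansion of β-lactones to γ-lactones, and the 5-exo opening of epoxides by a neighbouring carbonate. Ring C closes by 3-exo-tet attack of O1 on the benzylic carbon followed by cleavage of the old O1–C bond (net enlargement from five to six atoms), and the dioxolanone closes 5-exo-tet at the former C2 of the dihydrofuran. C2 of the flavan is set by inversion of the (S)-benzylic centre and, if the benzylic cation lives long enough to rotate, by the preference for the equatorial 2,3-trans aryl group; C3 is set by inversion at the former C2 of the dihydrofuran, the carbonate being anchored on the cis C4 oxygen so that only the 3,4-cis ring fusion can form; C4 is untouched. The step needs productive ionisation at the catechol-side carbon only: heterolysis of the more electron-rich ring-A benzylic C–O bond can only return because the carbonate stays tethered on the same face and no base is present to give a benzofuran, and 13 is the thermodynamic sink (five-membered carbonate, six-membered ether ring) whose own ionisation at C4 is likewise degenerate.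

Step 10
Reactants: 13 3,4-cyclic carbonate of (2R,3S,4S)-7-(allyloxy)-2-[3,4-bis(allyloxy)phenyl]chromane-3,4-diol (one quarter of the material)
Product: 14 (2R,3S,4S)-7-(allyloxy)-2-[3,4-bis(allyloxy)phenyl]-3,4-dihydro-2H-chromene-3,4-diol
Conditions: K2CO3 (cat.), MeOH, 0 °C → rt
Reagents that add atoms: none
Why: base-catalysed transesterification (methanolysis) of the cyclic carbonate should free the cis-diol without touching the stereocentres or the allyl ethers.

Step 11
Reactants: 14 (2R,3S,4S)-7-(allyloxy)-2-[3,4-bis(allyloxy)phenyl]-3,4-dihydro-2H-chromene-3,4-diol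
Product: 15 3,4-di-O-acetate of 14
Conditions: Ac2O, pyridine, DMAP (cat.), CH2Cl2, 0 °C
Reagents that add atoms: acetic anhydride, CC(=O)OC(C)=O
Why: O-acylation installs the axial 4-acetoxy leaving group and the 3-acetoxy participating group of the upper-unit donor.

Step 12
Reactants: 15 3,4-di-O-acetate of 14 (1 equiv); 13 3,4-cyclic carbonate (3 equiv, excess recovered)
Product: 17 protected dimer in which C4 of a (2R,3S)-3-acetoxy-7-(allyloxy)-2-[3,4-bis(allyloxy)phenyl]chroman-4-yl unit (3,4-trans, 4α) is bonded to C6 of carbonate 13, via acetoxonium triflate 16 (not isolated)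
Conditions: TMSOTf (0.2 equiv), CH2Cl2, −78 → −40 °C; Et3N quench
Reagents that add atoms: none
Why: Friedel–Crafts interflavanyl coupling, in which TMSOTf ionises the 4-acetate of 15, the 3-acetate closes the cis-fused acetoxonium ion 16, and C6 of 13 (para to O1, ortho to the 7-allyloxy group, less hindered than C8) should attack C4 from the face opposite the bridge to give the 3,4-trans bond, while the carbonate of 13 can ionise only with internal return.

Step 13
Reactants: 17 protected dimer
Product: 18 hexa-O-allyl ether of 19 (all six phenols allylated, the three alcohols free)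
Conditions: K2CO3, MeOH/THF, rt
Reagents that add atoms: none
Why: methanolysis (transesterification) removes the acetate and the cyclic carbonate while every phenol is still allylated, so that no phenoxide, quinone methide or air oxidation can arise under base.

Step 14
Reactants: 18 hexa-O-allyl ether of 19
Product: 19 (2R,3S,4S)-2-(3,4-dihydroxyphenyl)-6-[(2R,3S,4R)-2-(3,4-dihydroxyphenyl)-3,7-dihydroxy-3,4-dihydro-2H-chromen-4-yl]-3,4-dihydro-2H-chromene-3,4,7-triol
Conditions: Pd(PPh3)4 (10 mol%), morpholine, degassed THF/MeOH, rt, argon; Sephadex LH-20 (EtOH)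
Reagents that add atoms: none
Why: Tsuji–Trost deallylation, in which zerovalent palladium ionises each aryl allyl ether to a π-allyl complex that morpholine captures, is neutral, non-reducing and acid-free and should leave the benzylic C4–OH and all six stereocentres untouched.

**Compound list**

1 | 2,4-dihydroxyacetophenone | CC(=O)c1ccc(O)cc1O | starting material
2 | 1-[4-(allyloxy)-2-hydroxyphenyl]ethan-1-one | CC(=O)c1ccc(OCC=C)cc1O | intermediate
3 | 3,4-dihydroxybenzaldehyde | O=Cc1ccc(O)c(O)c1 | starting material
4 | 3,4-bis(allyloxy)benzaldehyde | O=Cc1ccc(OCC=C)c(OCC=C)c1 | intermediate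
5 | (E)-1-[4-(allyloxy)-2-hydroxyphenyl]-3-[3,4-bis(allyloxy)phenyl]prop-2-en-1-one | C=CCOc1ccc(C(=O)/C=C/c2ccc(OCC=C)c(OCC=C)c2)c(O)c1 | intermediate
6 | (E)-1-{4-(allyloxy)-2-[(triisopropylsilyl)oxy]phenyl}-3-[3,4-bis(allyloxy)phenyl]prop-2-en-1-one | C=CCOc1ccc(C(=O)/C=C/c2ccc(OCC=C)c(OCC=C)c2)c(O[Si](C(C)C)(C(C)C)C(C)C)c1 | intermediate
7 | {4-(allyloxy)-2-[(triisopropylsilyl)oxy]phenyl}[(2R,3S)-3-[3,4-bis(allyloxy)phenyl]oxiran-2-yl]methanone | C=CCOc1ccc(C(=O)[C@@H]2O[C@H]2c3ccc(OCC=C)c(OCC=C)c3)c(O[Si](C(C)C)(C(C)C)C(C)C)c1 | intermediate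
8 | (S)-{4-(allyloxy)-2-[(triisopropylsilyl)oxy]phenyl}[(2S,3S)-3-[3,4-bis(allyloxy)phenyl]oxiran-2-yl]methanol (erythro) | C=CCOc1ccc([C@H](O)[C@@H]2O[C@H]2c3ccc(OCC=C)c(OCC=C)c3)c(O[Si](C(C)C)(C(C)C)C(C)C)c1 | intermediate
9 | tetrabutylammonium 5-(allyloxy)-2-{(S)-hydroxy[(2S,3S)-3-[3,4-bis(allyloxy)phenyl]oxiran-2-yl]methyl}phenolate (not isolated) | C=CCOc1ccc([C@H](O)[C@@H]2O[C@H]2c3ccc(OCC=C)c(OCC=C)c3)c([O-])c1.CCCC[N+](CCCC)(CCCC)CCCC | intermediate
10 | (2S,3S)-6-(allyloxy)-2-{(S)-[3,4-bis(allyloxy)phenyl](hydroxy)methyl}-2,3-dihydro-1-benzofuran-3-ol (2,3-cis) | C=CCOc1ccc2c(c1)O[C@@H]([C@H](c3ccc(OCC=C)c(OCC=C)c3)O)[C@H]2O | intermediate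
11 | six-membered cyclic carbonate (1,3-dioxan-2-one) of 10, cis-fused to the dihydrofuran ring, configuration as in 10 | C=CCOc1ccc2c(c1)O[C@H]3[C@H](c4ccc(OCC=C)c(OCC=C)c4)OC(=O)O[C@@H]23 | intermediate
12 | oxiranium zwitterion: O1 bridging the old C2 and the benzylic carbon, BF3-bound carbonate on the ring-A benzylic oxygen (not isolated) | C=CCOc1ccc2c(c1)[O+]3[C@@H]([C@H]3c4ccc(OCC=C)c(OCC=C)c4)[C@H]2OC(=O)O[B-](F)(F)F | intermediate
13 | 3,4-cyclic carbonate of (2R,3S,4S)-7-(allyloxy)-2-[3,4-bis(allyloxy)phenyl]chromane-3,4-diol (2,3-trans-3,4-cis) | C=CCOc1ccc2c(c1)O[C@H](c3ccc(OCC=C)c(OCC=C)c3)[C@H]4OC(=O)O[C@@H]24 | intermediate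
14 | (2R,3S,4S)-7-(allyloxy)-2-[3,4-bis(allyloxy)phenyl]-3,4-dihydro-2H-chromene-3,4-diol | C=CCOc1ccc2c(c1)O[C@H](c3ccc(OCC=C)c(OCC=C)c3)[C@@H](O)[C@H]2O | intermediate
15 | 3,4-di-O-acetate of 14 | C=CCOc1ccc2c(c1)O[C@H](c3ccc(OCC=C)c(OCC=C)c3)[C@@H](OC(C)=O)[C@H]2OC(C)=O | intermediate
16 | cis-fused 2-methyl-1,3-dioxolan-2-ylium (acetoxonium) triflate spanning O3 and C4 of the donor (not isolated) | C=CCOc1ccc2c(c1)O[C@H](c3ccc(OCC=C)c(OCC=C)c3)[C@H]4O[C+](C)O[C@@H]24.[O-]S(=O)(=O)C(F)(F)F | intermediate
17 | protected dimer: (2R,3S)-3-acetoxy-7-(allyloxy)-2-[3,4-bis(allyloxy)phenyl]chroman-4-yl unit (3,4-trans) bonded through C4 to C6 of carbonate 13 | C=CCOc1ccc2c(c1)O[C@H](c3ccc(OCC=C)c(OCC=C)c3)[C@@H](OC(C)=O)[C@@H]2c5cc6c(cc5OCC=C)O[C@H](c7ccc(OCC=C)c(OCC=C)c7)[C@H]8OC(=O)O[C@@H]68 | intermediate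
18 | hexa-O-allyl ether of 19 (phenols allylated, three alcohols free) | C=CCOc1ccc2c(c1)O[C@H](c3ccc(OCC=C)c(OCC=C)c3)[C@@H](O)[C@@H]2c5cc6c(cc5OCC=C)O[C@H](c7ccc(OCC=C)c(OCC=C)c7)[C@@H](O)[C@H]6O | intermediate
19 | (2R,3S,4S)-2-(3,4-dihydroxyphenyl)-6-[(2R,3S,4R)-2-(3,4-dihydroxyphenyl)-3,7-dihydroxy-3,4-dihydro-2H-chromen-4-yl]-3,4-dihydro-2H-chromene-3,4,7-triol | Oc1ccc2c(c1)O[C@H](c1ccc(O)c(O)c1)[C@@H](O)[C@@H]2c1cc2c(cc1O)O[C@H](c1ccc(O)c(O)c1)[C@@H](O)[C@H]2O | target

**Step count and risks**

Total steps: 14. Longest linear sequence: 13 (steps 1 and 3 to 14; step 2 is a side branch).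

Step 9 (key step). The shift may fail in three ways: ionisation at the ring-A benzylic carbon followed by proton loss to a benzofuran; capture of the benzylic cation without migration of O1; or decarboxylation of the boron-bound carbonate. The fallback closes the pyran ring directly at the ketone stage by known chemistry and sets out from epoxy ketone 7. TBAF in THF frees the 2'-phenol, which should open the epoxide at the benzylic β-carbon (6-endo, inversion), as 2'-hydroxychalcone epoxides without a 6'-substituent do, to give the trans-dihydroflavonol (2R,3R)-7-(allyloxy)-2-[3,4-bis(allyloxy)phenyl]-3-hydroxychroman-4-one F1. Reduction with LiBH(s-Bu)3 in THF at −78 °C, with hydride delivered from the equatorial side, should give the 3,4-cis-diol 14. CDI with catalytic DMAP then closes the five-membered carbonate, and the fallback rejoins the route at 13.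

Step 12 (coupling). The coupling may be spoiled by self-condensation of the donor, by attack at C8 instead of C6, or by ring-opening ionisation of the carbonate of the acceptor. The fallback uses the lower unit at the ketone level, where C4 cannot ionise, and sets out from diol 14. MnO2 in CH2Cl2 should oxidise only the benzylic 4-hydroxyl to the dihydroflavonol F1 (the same compound as above). F1 (3 equiv) and diacetate 15 are coupled with TMSOTf at −78 °C to the dimeric ketone F2, the 3-O-acetyl-(4α→6)-linked flavanyl-dihydroflavonol. LiBH(s-Bu)3 at −78 °C then reduces the 4-ketone to the 3,4-cis-diol F3, the 3-O-acetate of 18. K2CO3 in methanol removes the acetate, and the fallback rejoins the route at 18.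

Step 5 (asymmetric epoxidation). The electron-rich enone may add hydroperoxide slowly, the ortho-silyloxy group may twist the aroyl ring and erode facial selectivity, or the peroxide may cleave the silyl ether. The fallback reverses the order of the two stereo-defining events and sets out from chalcone 6. Corey–Bakshi–Shibata reduction ((S)-2-methyl-CBS-oxazaborolidine, catecholborane, toluene, −78 °C, the silyloxyaryl group taken as the large substituent) should give the allylic alcohol (R,E)-1-{4-(allyloxy)-2-[(triisopropylsilyl)oxy]phenyl}-3-[3,4-bis(allyloxy)phenyl]prop-2-en-1-ol F4. A matched, erythro-selective Sharpless epoxidation of this secondary allylic alcohol (Ti(OiPr)4, L-(+)-diisopropyl tartrate, t-BuOOH, 4 Å molecular sieves, CH2Cl2, −20 °C) should then give epoxy alcohol 8, where the fallback rejoins the route.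

Further compounds
F1 | step 9 | (2R,3R)-7-(allyloxy)-2-[3,4-bis(allyloxy)phenyl]-3-hydroxychroman-4-one | C=CCOc1ccc2c(c1)O[C@H](c3ccc(OCC=C)c(OCC=C)c3)[C@@H](O)C2=O
F2 | step 12 | dimeric ketone: (2R,3S)-3-acetoxy-7-(allyloxy)-2-[3,4-bis(allyloxy)phenyl]chroman-4-yl unit (3,4-trans) bonded through C4 to C6 of F1 | C=CCOc1ccc2c(c1)O[C@H](c3ccc(OCC=C)c(OCC=C)c3)[C@@H](OC(C)=O)[C@@H]2c5cc6c(cc5OCC=C)O[C@H](c7ccc(OCC=C)c(OCC=C)c7)[C@@H](O)C6=O
F3 | step 12 | 3-O-acetate (upper unit) of 18, lower unit as 2,3-trans-3,4-cis-diol | C=CCOc1ccc2c(c1)O[C@H](c3ccc(OCC=C)c(OCC=C)c3)[C@@H](OC(C)=O)[C@@H]2c5cc6c(cc5OCC=C)O[C@H](c7ccc(OCC=C)c(OCC=C)c7)[C@@H](O)[C@H]6O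
F4 | step 5 | (R,E)-1-{4-(allyloxy)-2-[(triisopropylsilyl)oxy]phenyl}-3-[3,4-bis(allyloxy)phenyl]prop-2-en-1-ol | C=CCOc1ccc([C@H](O)/C=C/c3ccc(OCC=C)c(OCC=C)c3)c(O[Si](C(C)C)(C(C)C)C(C)C)c1
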